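(Its constants are invented; no experiment stands behind them.)

At 25 °C the left-handed substrate meets the reagent 7.47 times as fast as the right-handed substrate does, so the question was what became of the slower hand.

    left-handed substrate + racemization catalyst ⇌ right-handed substrate + racemization catalyst, rate k1*[racemization catalyst]*[left-handed substrate] forward; the back reaction follows from the equilibrium constant (k1 = 0.141 /M/s, Ea1 = 40.0 kJ/mol)
    precatalyst ⇌ racemization catalyst (K2 = 0.803, k2 = 2.87 × 10⁻⁴ /s, Ea2 = 100 kJ/mol, ΔH2 = −33.0 kJ/mol)
    reagent + right-handed substrate → right-handed product (k3 = 3.28 × 10⁻⁴ /M/s, Ea3 = 77.0 kJ/mol)
    reagent + left-handed substrate → left-handed product (k4 = 0.00245 /M/s, Ea4 = 66.0 kJ/mol)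
    (constants at 25 °C)

| setting | oak | maple | elm | birch |
|---|---|---|---|---|
| left-handed substrate | 0.20 M | 0.20 M | 0.20 M | 0.20 M |
| reagent | 3.00 equiv | 3.00 equiv | 3.00 equiv | 3.00 equiv |
| precatalyst | 0.5 mol% | 0.5 mol% | 0.5 mol% | 0.5 mol% |
| right-handed substrate | 0.20 M | 0.20 M | 0.20 M | 0.20 M |
| temperature | 40 °C | 10 °C | −5 °C | 25 °C |
| time | 2.5 h | 2.5 h | 2.5 h | 2.5 h |

- reagent is single-handed; left-handed substrate and right-handed substrate are mirror images of each other, charged as a racemate, each of them at the stated concentration
- at 25 °C the constants are as listed, elsewhere as the activation energies and enthalpies make them
- an excess is the difference of the two amounts in percent of their sum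
- an excess is below zero if the other one leads
- the handed part of reagent does not stay in what it makes, so the products of the two hands are mirror images too

* the best flask by excess of left-handed product over right-handed product; "all alike" if 1.5 percentage points covers them all (oak / maple / elm / birch / all alike)
* excess of left-handed product over right-handed product at the end, oak
* excess of left-handed product over right-handed product at the end, maple
* excess of left-handed product over right-handed product at the end, elm
* excess of left-handed product over right-handed product at the end, birch

I reckoned on birch, where the constants stand as listed, and ranked its rates from the fastest. With reagent at its charge, the left-handed substrate had a pseudo-first-order half-life of 7.86 min. Precatalyst and racemization catalyst moved toward 44.5 % active with a half-life of 17.9 min, which is slower than the first rung.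

The next rung was the right-handed substrate, facing reagent at two parts of the left-handed charge. Its way into right-handed product had a half-life of 1.47 h, and its way through the catalyst into left-handed product had one of 3.07 h, which is slower. By these half-lives, left-handed substrate formed this way met reagent far sooner than it could racemize back. I treated racemization as the small exit and computed that correction alone. The two exits compete, so I reckoned 32.4 % as the leak, the share of departing right-handed substrate that ends as left-handed product. Once the right-handed substrate has drained, the excess equals the leak. In 2.5 h birch kept 17.4 % of its right-handed charge by this reckoning, which made the excess 38.8 %. Cooling slows the right-hand step more than the left-hand step, taking the selectivity factor from 6.0 in oak to 12.3 in elm, so I ranked elm first.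

The forecast named elm and gave 10 %, 43 %, 76 % and 20 % for oak, maple, elm and birch, holding that in the warmer flasks “the excess falls to what racemization can divert from right to left”, and its birch figure stood below mine.

The flasks gave 14.6 %, 61.5 %, 80.8 % and 34.8 % in that order, so elm was best, and birch fell short of my reckoning, keeping 25 % of its right-handed charge. After 25.0 h birch held 0 % right-handed substrate and an excess of 29.4 %, against the leak of 32.4 %. Oak kept 1.9 % of its right-handed charge at the end, so I read its 14.6 % as oak's own leak, lower than birch's. Elm stopped at 80.8 % with 95 % of its right-handed charge still standing, and after 25.0 h the same flask gave 58.1 %, so the short time given kept elm's excess higher by 23 percentage points.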